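**Assumption:** the target has no stereocentre and no stereogenic double bond, so it is achiral and the "single enantiomer" is the compound as drawn. Transient intermediates that are racemic or diastereomeric mixtures are written without stereodescriptors.

## Retrosynthetic overview

1. The pyranone and oxepine rings are opened together: target ⇐ 2'-hydroxychalcone **19** carrying an α-aryloxy enal on the B-ring (oxa-Michael closes the pyranone, intramolecular aldol condensation closes the oxepine, then a double-bond shift).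
2. Chalcone ⇐ Claisen–Schmidt union of acetophenone **9** (A-ring) and aldehyde **17** (B-ring with the enol-ether side chain as an allylic alcohol).
3. **9** ⇐ 2',4'-dihydroxy-6'-methoxyacetophenone: chromene ring first (propargyl ether, thermal cyclization), then the prenyl group by O-prenylation and para-Claisen–Cope shift.
4. **17** ⇐ 2-hydroxy-4,5-dimethoxybenzaldehyde and ethyl 2-bromoisovalerate: O-alkylation, then selenoxide dehydrogenation to the tetrasubstituted enol ether, then ester reduction.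
5. Ring order: dimethylpyran (step 2), then pyranone and oxepine together (step 11).

## Route

### A-ring fragment

**Step 1**
Reactants: 1 1-(2,4-dihydroxy-6-methoxyphenyl)ethan-1-one; 2 3-chloro-3-methylbut-1-yne
Product: 3 1-{2-hydroxy-6-methoxy-4-[(2-methylbut-3-yn-2-yl)oxy]phenyl}ethan-1-one
Conditions: K2CO3 (2 equiv), KI, CuI (cat.), acetone, reflux
Reagents that add atoms: none
Why: Williamson-type O-alkylation in which only the free 4-OH reacts, because the 2-OH is tied up in a hydrogen bond to the acetyl group.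

**Step 2**
Reactants: 3 1-{2-hydroxy-6-methoxy-4-[(2-methylbut-3-yn-2-yl)oxy]phenyl}ethan-1-one
Product: 5 1-(5-hydroxy-7-methoxy-2,2-dimethyl-2H-chromen-6-yl)ethan-1-one, via o-quinone methide 4 (not isolated)
Conditions: PhNEt2, 190 °C, Ar
Reagents that add atoms: none
Why: Propargyl Claisen rearrangement to C3 (the ortho carbon next to the chelated OH, as in resacetophenone ethers), then 1,5-H shift and oxa-6π electrocyclization give the chromene; any minor linear isomer is removed by chromatography.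

**Step 3**
Reactants: 5 1-(5-hydroxy-7-methoxy-2,2-dimethyl-2H-chromen-6-yl)ethan-1-one; 6 1-bromo-3-methylbut-2-ene (prenyl bromide)
Product: 7 1-{7-methoxy-2,2-dimethyl-5-[(3-methylbut-2-en-1-yl)oxy]-2H-chromen-6-yl}ethan-1-one
Conditions: K2CO3 (3 equiv), acetone, reflux
Reagents that add atoms: none
Why: Williamson O-alkylation of the only phenol, which is slow because of chelation but reliable in refluxing acetone.

**Step 4**
Reactants: 7 1-{7-methoxy-2,2-dimethyl-5-[(3-methylbut-2-en-1-yl)oxy]-2H-chromen-6-yl}ethan-1-one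
Product: 9 1-[5-hydroxy-7-methoxy-2,2-dimethyl-8-(3-methylbut-2-en-1-yl)-2H-chromen-6-yl]ethan-1-one, via ortho-dienone 8 (not isolated)
Conditions: PhNEt2, 200 °C, sealed tube, Ar
Reagents that add atoms: none
Why: Both ortho positions are blocked, so the aromatic Claisen rearrangement is followed by a Cope shift to the only free (para) carbon C8; the two allylic inversions deliver a normal prenyl group (para-Claisen–Cope rearrangement).

### B-ring fragment

**Step 5**
Reactants: 10 2-hydroxy-4,5-dimethoxybenzaldehyde; 11 ethyl 2-bromo-3-methylbutanoate (racemic)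
Product: 12 ethyl 2-(2-formyl-4,5-dimethoxyphenoxy)-3-methylbutanoate (racemic)
Conditions: K2CO3 (2 equiv), DMF, 70 °C
Reagents that add atoms: none
Why: SN2 O-alkylation of the phenoxide by the α-bromo ester; the hindered, weakly acidic α-CH does not cyclize onto the electron-rich aldehyde at this temperature.

**Step 6**
Reactants: 12 ethyl 2-(2-formyl-4,5-dimethoxyphenoxy)-3-methylbutanoate
Product: 13 ethyl 2-[2-(diethoxymethyl)-4,5-dimethoxyphenoxy]-3-methylbutanoate (racemic)
Conditions: HC(OEt)3, EtOH, p-TsOH (2 mol %), 25 °C; Et3N quench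
Reagents that add atoms: triethyl orthoformate, CCOC(OCC)OCC
Why: Acid-catalysed acetalization driven by the orthoformate masks the aldehyde against the enolate and hydride steps that follow.

**Step 7**
Reactants: 13 ethyl 2-[2-(diethoxymethyl)-4,5-dimethoxyphenoxy]-3-methylbutanoate
Product: 15 ethyl 2-[2-(diethoxymethyl)-4,5-dimethoxyphenoxy]-3-methylbut-2-enoate, via α-selenide 14 (not isolated)
Conditions: LDA (1.3 equiv), THF, −78 °C; PhSeBr, −78 → 0 °C; then 30% H2O2, pyridine, CH2Cl2, 0 → 25 °C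
Reagents that add atoms: phenylselenenyl bromide, Br[Se]c1ccccc1 (its PhSe group is held only by 14 and leaves again on elimination)
Why: α-Selenenylation of the ester enolate and selenoxide syn-elimination; the only β-hydrogen is the isopropyl methine, so the tetrasubstituted aryl enol ether C(OAr)=CMe2 is the sole possible alkene.

**Step 8**
Reactants: 15 ethyl 2-[2-(diethoxymethyl)-4,5-dimethoxyphenoxy]-3-methylbut-2-enoate
Product: 17 2-[(1-hydroxy-3-methylbut-2-en-2-yl)oxy]-4,5-dimethoxybenzaldehyde, via acetal alcohol 16 (not isolated)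
Conditions: DIBAL-H (2.5 equiv), CH2Cl2, −78 °C; aq. Rochelle salt; then PPTS (10 mol %), acetone–H2O 10:1, 25 °C, 30 min; NaHCO3
Reagents that add atoms: water, O
Why: DIBAL 1,2-reduction of the ester gives the allylic alcohol, and the acetal of the very electron-rich benzaldehyde hydrolyses orders of magnitude faster than the β,β-disubstituted aryl enol ether is protonated at pH 3–4.

### Union and ring closures

**Step 9**
Reactants: 9 1-[5-hydroxy-7-methoxy-2,2-dimethyl-8-(3-methylbut-2-en-1-yl)-2H-chromen-6-yl]ethan-1-one; 17 2-[(1-hydroxy-3-methylbut-2-en-2-yl)oxy]-4,5-dimethoxybenzaldehyde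
Product: 18 (2E)-3-{2-[(1-hydroxy-3-methylbut-2-en-2-yl)oxy]-4,5-dimethoxyphenyl}-1-[5-hydroxy-7-methoxy-2,2-dimethyl-8-(3-methylbut-2-en-1-yl)-2H-chromen-6-yl]prop-2-en-1-one
Conditions: KOH (10 equiv), EtOH, 25 °C, 48 h, Ar; aq. NH4Cl work-up
Reagents that add atoms: none
Why: Claisen–Schmidt aldol condensation of the methyl ketone with the only aldehyde present gives the E-chalcone; the enol ether, allylic alcohol and alkenes are inert to base.

**Step 10**
Reactants: 18 the chalcone allylic alcohol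
Product: 19 2-(2-{(1E)-3-[5-hydroxy-7-methoxy-2,2-dimethyl-8-(3-methylbut-2-en-1-yl)-2H-chromen-6-yl]-3-oxoprop-1-en-1-yl}-4,5-dimethoxyphenoxy)-3-methylbut-2-enal
Conditions: activated MnO2 (20 equiv), CH2Cl2, 25 °C
Reagents that add atoms: none
Why: MnO2 oxidises only the allylic alcohol to the enal under neutral conditions and leaves the chelated phenol, enone, enol ether and isolated alkenes untouched.

**Step 11**
Reactants: 19 the chalcone enal
Product: 23 target oxepino-fused pyranoflavone (CNP0192589.0), via flavanone 20 (not isolated), via aldol adduct 21 (not isolated), via 3-alkylidene flavanone 22 (not isolated)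
Conditions: piperidine (3 equiv), 4 Å MS, degassed n-BuOH (0.01 M), 100 °C, Ar; then DBU (1 equiv), 100 °C
Reagents that add atoms: none
Why: Intramolecular oxa-Michael addition of the 2'-phenoxide closes the pyranone, the resulting C3 enol(ate) closes the seven-membered oxepine by intramolecular aldol condensation onto the piperidine-activated enal, and the exocyclic C3=CH bond then shifts into the ring (3-alkylideneflavanone → 3-alkylflavone prototropic isomerization), which removes all transient stereocentres and gives the achiral target.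

## Compound list

1 | 1-(2,4-dihydroxy-6-methoxyphenyl)ethan-1-one | CC(=O)c1c(O)cc(O)cc1OC | starting material
2 | 3-chloro-3-methylbut-1-yne | CC(C)(Cl)C#C | starting material
3 | 1-{2-hydroxy-6-methoxy-4-[(2-methylbut-3-yn-2-yl)oxy]phenyl}ethan-1-one | CC(=O)c1c(O)cc(OC(C)(C)C#C)cc1OC | intermediate
4 | 4-acetyl-3-hydroxy-5-methoxy-2-(3-methylbut-2-en-1-ylidene)cyclohexa-3,5-dien-1-one (o-quinone methide) | CC(=O)C1=C(O)C(=CC=C(C)C)C(=O)C=C1OC | intermediate (not isolated)
5 | 1-(5-hydroxy-7-methoxy-2,2-dimethyl-2H-chromen-6-yl)ethan-1-one | CC(=O)c1c(O)c2C=CC(C)(C)Oc2cc1OC | intermediate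
6 | 1-bromo-3-methylbut-2-ene | CC(C)=CCBr | starting material
7 | 1-{7-methoxy-2,2-dimethyl-5-[(3-methylbut-2-en-1-yl)oxy]-2H-chromen-6-yl}ethan-1-one | CC(=O)c1c(OCC=C(C)C)c2C=CC(C)(C)Oc2cc1OC | intermediate
8 | 6-acetyl-7-methoxy-2,2-dimethyl-6-(2-methylbut-3-en-2-yl)-2H-chromen-5(6H)-one (ortho-dienone, racemic) | CC(=O)C1(C(C)(C)C=C)C(=O)C2=C(OC(C)(C)C=C2)C=C1OC | intermediate (not isolated)
9 | 1-[5-hydroxy-7-methoxy-2,2-dimethyl-8-(3-methylbut-2-en-1-yl)-2H-chromen-6-yl]ethan-1-one | CC(=O)c1c(O)c2C=CC(C)(C)Oc2c(CC=C(C)C)c1OC | intermediate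
10 | 2-hydroxy-4,5-dimethoxybenzaldehyde | O=Cc1cc(OC)c(OC)cc1O | starting material
11 | ethyl 2-bromo-3-methylbutanoate (racemic) | CCOC(=O)C(Br)C(C)C | starting material
12 | ethyl 2-(2-formyl-4,5-dimethoxyphenoxy)-3-methylbutanoate (racemic) | CCOC(=O)C(Oc1cc(OC)c(OC)cc1C=O)C(C)C | intermediate
13 | ethyl 2-[2-(diethoxymethyl)-4,5-dimethoxyphenoxy]-3-methylbutanoate (racemic) | CCOC(=O)C(Oc1cc(OC)c(OC)cc1C(OCC)OCC)C(C)C | intermediate
14 | ethyl 2-[2-(diethoxymethyl)-4,5-dimethoxyphenoxy]-3-methyl-2-(phenylselanyl)butanoate (racemic) | CCOC(=O)C([Se]c1ccccc1)(Oc1cc(OC)c(OC)cc1C(OCC)OCC)C(C)C | intermediate (not isolated)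
15 | ethyl 2-[2-(diethoxymethyl)-4,5-dimethoxyphenoxy]-3-methylbut-2-enoate | CCOC(=O)C(Oc1cc(OC)c(OC)cc1C(OCC)OCC)=C(C)C | intermediate
16 | 2-[2-(diethoxymethyl)-4,5-dimethoxyphenoxy]-3-methylbut-2-en-1-ol | OCC(Oc1cc(OC)c(OC)cc1C(OCC)OCC)=C(C)C | intermediate (not isolated)
17 | 2-[(1-hydroxy-3-methylbut-2-en-2-yl)oxy]-4,5-dimethoxybenzaldehyde | OCC(Oc1cc(OC)c(OC)cc1C=O)=C(C)C | intermediate
18 | (2E)-3-{2-[(1-hydroxy-3-methylbut-2-en-2-yl)oxy]-4,5-dimethoxyphenyl}-1-[5-hydroxy-7-methoxy-2,2-dimethyl-8-(3-methylbut-2-en-1-yl)-2H-chromen-6-yl]prop-2-en-1-one | O=C(/C=C/c1cc(OC)c(OC)cc1OC(CO)=C(C)C)c1c(O)c2C=CC(C)(C)Oc2c(CC=C(C)C)c1OC | intermediate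
19 | 2-(2-{(1E)-3-[5-hydroxy-7-methoxy-2,2-dimethyl-8-(3-methylbut-2-en-1-yl)-2H-chromen-6-yl]-3-oxoprop-1-en-1-yl}-4,5-dimethoxyphenoxy)-3-methylbut-2-enal | O=C(/C=C/c1cc(OC)c(OC)cc1OC(C=O)=C(C)C)c1c(O)c2C=CC(C)(C)Oc2c(CC=C(C)C)c1OC | intermediate
20 | 2-{4,5-dimethoxy-2-[(3-methyl-1-oxobut-2-en-2-yl)oxy]phenyl}-5-methoxy-8,8-dimethyl-6-(3-methylbut-2-en-1-yl)-2,3-dihydro-4H,8H-pyrano[2,3-h]chromen-4-one (flavanone, racemic) | O=C1CC(c2cc(OC)c(OC)cc2OC(C=O)=C(C)C)Oc2c1c(OC)c(CC=C(C)C)c1OC(C)(C)C=Cc12 | intermediate (not isolated)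
21 | oxepine-closed aldol adduct: flavanone C3 bonded to CH(OH)–C(=CMe2)–O–C2' (diastereomer mixture) | O=C1C2C(O)C(=C(C)C)Oc3cc(OC)c(OC)cc3C2Oc2c1c(OC)c(CC=C(C)C)c1OC(C)(C)C=Cc12 | intermediate (not isolated)
22 | 3-alkylidene flavanone: exocyclic C3=CH inside the oxepine, C2–H still present (racemic) | O=C1C2=CC(=C(C)C)Oc3cc(OC)c(OC)cc3C2Oc2c1c(OC)c(CC=C(C)C)c1OC(C)(C)C=Cc12 | intermediate (not isolated)
23 | CNP0192589.0: 4',5'-dimethoxy-5-methoxy-6-prenyl-7,8-(2,2-dimethylpyrano)flavone with a C3–CH2–C(=CMe2)–O–C2' oxepine bridge (achiral) | COc1cc2c(cc1OC)-c1oc3c4c(c(CC=C(C)C)c(OC)c3c(=O)c1CC(=C(C)C)O2)OC(C)(C)C=C4 | target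

## Step count and risks

Total steps: 11 (A-ring fragment steps 1–4, B-ring fragment steps 5–8, union and closure steps 9–11).
Longest linear sequence: 7 steps (5–8 then 9–11, or equally 1–4 then 9–11).

**Step 11 (domino oxa-Michael / aldol / isomerization).** The seven-membered aldol onto a hindered enal may stall at the chalcone/flavanone stage, or the double bond may settle elsewhere. The fallback forms the C3–CH2 bond first and closes the oxepine by aldol condensation onto the less hindered aryl aldehyde. It sets out from 16 (isolated by leaving out the PPTS treatment in step 8) and from 9, and returns at 23.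
- 16 is brominated (CBr4, PPh3, 2,6-lutidine, CH2Cl2, 0 °C) to the allylic bromide 1-[(1-bromo-3-methylbut-2-en-2-yl)oxy]-2-(diethoxymethyl)-4,5-dimethoxybenzene F1.
- The dilithio dianion of 9 (LiHMDS 2.2 equiv, THF, −78 °C) is C-alkylated with it to the ketone 4-[2-(diethoxymethyl)-4,5-dimethoxyphenoxy]-1-(chromenyl)-5-methylhex-4-en-1-one F2.
- PPTS in wet acetone frees the keto aldehyde F3.
- Intramolecular aldol condensation (KOH, EtOH, 25 °C) closes the oxepine to the 4-aroyl-7,8-dimethoxy-2-(propan-2-ylidene)-2,3-dihydro-1-benzoxepine F4.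
- NaOAc in refluxing EtOH brings about the oxa-Michael closure to the 2,3-dihydro target (flavanone) F5.
- Mukaiyama dehydrogenation (LiHMDS, then N-tert-butylbenzenesulfinimidoyl chloride, THF, −78 °C) gives 23.

**Step 4 (para-Claisen–Cope).** The dienone carrying the acetyl group may deacylate or lose the prenyl group at 200 °C. The fallback installs the prenyl group by cross-coupling. It sets out from 5 and returns at 9.
- 5 is iodinated at its only free aromatic position (benzyltrimethylammonium dichloroiodate, NaHCO3, CH2Cl2–MeOH, 25 °C) to 1-(5-hydroxy-8-iodo-7-methoxy-2,2-dimethyl-2H-chromen-6-yl)ethan-1-one F6.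
- Stille coupling with tributyl(3-methylbut-2-en-1-yl)stannane (Pd(PPh3)4, DMF, 90 °C) gives 9.

**Step 7 (selenoxide dehydrogenation of a hindered α-aryloxy ester).** Enolization or selenenylation at the crowded α-carbon may be poor. The fallback builds the enol ether by olefination instead. It sets out from 10 and returns at 15.
- Rh2(OAc)4-catalysed O–H insertion of ethyl diazo(diethoxyphosphoryl)acetate into the phenol (toluene, 80 °C) gives ethyl 2-(diethoxyphosphoryl)-2-(2-formyl-4,5-dimethoxyphenoxy)acetate F7.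
- Acetalization (HC(OEt)3, EtOH, cat. TsOH) gives the diethyl acetal F8.
- Horner–Wadsworth–Emmons olefination with acetone (NaH, THF, 0 °C → reflux) gives 15.

## Further compounds

F1 | step 11 | 1-[(1-bromo-3-methylbut-2-en-2-yl)oxy]-2-(diethoxymethyl)-4,5-dimethoxybenzene | CCOC(OCC)c1cc(OC)c(OC)cc1OC(CBr)=C(C)C
F2 | step 11 | 4-[2-(diethoxymethyl)-4,5-dimethoxyphenoxy]-1-[5-hydroxy-7-methoxy-2,2-dimethyl-8-(3-methylbut-2-en-1-yl)-2H-chromen-6-yl]-5-methylhex-4-en-1-one | CCOC(OCC)c1cc(OC)c(OC)cc1OC(CCC(=O)c1c(O)c2C=CC(C)(C)Oc2c(CC=C(C)C)c1OC)=C(C)C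
F3 | step 11 | 2-({6-[5-hydroxy-7-methoxy-2,2-dimethyl-8-(3-methylbut-2-en-1-yl)-2H-chromen-6-yl]-2-methyl-6-oxohex-2-en-3-yl}oxy)-4,5-dimethoxybenzaldehyde | O=Cc1cc(OC)c(OC)cc1OC(CCC(=O)c1c(O)c2C=CC(C)(C)Oc2c(CC=C(C)C)c1OC)=C(C)C
F4 | step 11 | [7,8-dimethoxy-2-(propan-2-ylidene)-2,3-dihydro-1-benzoxepin-4-yl][5-hydroxy-7-methoxy-2,2-dimethyl-8-(3-methylbut-2-en-1-yl)-2H-chromen-6-yl]methanone | CC(C)=C1CC(C(=O)c2c(O)c3C=CC(C)(C)Oc3c(CC=C(C)C)c2OC)=Cc2cc(OC)c(OC)cc2O1
F5 | step 11 | 2,3-dihydro derivative of the target (oxepine-fused flavanone, racemic) | O=C1C2CC(=C(C)C)Oc3cc(OC)c(OC)cc3C2Oc2c1c(OC)c(CC=C(C)C)c1OC(C)(C)C=Cc12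
F6 | step 4 | 1-(5-hydroxy-8-iodo-7-methoxy-2,2-dimethyl-2H-chromen-6-yl)ethan-1-one | CC(=O)c1c(O)c2C=CC(C)(C)Oc2c(I)c1OC
F7 | step 7 | ethyl 2-(diethoxyphosphoryl)-2-(2-formyl-4,5-dimethoxyphenoxy)acetate | CCOC(=O)C(Oc1cc(OC)c(OC)cc1C=O)P(=O)(OCC)OCC
F8 | step 7 | ethyl 2-[2-(diethoxymethyl)-4,5-dimethoxyphenoxy]-2-(diethoxyphosphoryl)acetate | CCOC(=O)C(Oc1cc(OC)c(OC)cc1C(OCC)OCC)P(=O)(OCC)OCC
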